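The plan rests on disconnecting the aryl ether bond C8a–O1 in ring C of the flavanone half. Ring A carries O1 on C8a, the carbon para to C6 where the C6–C8'' biaryl bond starts. A ring A made from 5-bromoresorcinol therefore has its bromine exactly at that position. The precursor is an open-chain (1S,3S)-1,3-diol. It has Br on C8a and the perbenzylated apigenin on C6, and the (S)-carbinol of the future C2 is already set by asymmetric transfer hydrogenation. One copper-catalysed O-arylation closes ring C as a flavan-4-ol and leaves the C2–O bond alone, so C2 is carried through. Oxidation at C4 and hydrogenolysis of six benzyl ethers finish the synthesis.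

Key step: step 11

Assumption: the target string fixes only C2 and leaves the hindered C6–C8'' axis undefined. Every biaryl compound below is therefore drawn without an axial descriptor and is expected as a pair of atropisomers that are carried on together.

Design remarks
- **C6 handle.** It is an iodine placed between two free hydroxyls by electrophilic substitution. Strong-base metalation is avoided because it would attack the C–Br bond and the benzylic CH2 groups.
- **Acetyl group.** It goes onto ring A before the flavone is attached. Acylation of the finished biaryl would have to discriminate against C6'' of the flavone.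
- **Side chain.** The chain and both carbinols are finished before the coupling, so the flavone never meets enolates, ruthenium hydride or borohydride.
- **Halogens.** Both sit on the electrophile and are addressed in turn, iodine by palladium and bromine by copper. The boron partner carries no halogen and cannot self-couple.
- **Stereochemical check.** The anti (1S,3S)-diol maps onto the 2,4-cis (2S,4S)-flavan-4-ol. The (S)-carbinol requires the (S,S)-diamine ligand. The C4 hydroxyl stays free because it cannot cyclise and is oxidised two steps later.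

Step 1
Reactants: 1 5-bromoresorcinol
Product: 2 1-(2-bromo-4,6-dihydroxyphenyl)ethan-1-one
Conditions: AcOH (1.2 equiv), BF3·OEt2 (solvent), 85 °C; then H2O
Reagents that add atoms: acetic acid, CC(=O)O
Why: Friedel–Crafts C-acylation of a resorcinol (Nencki type) goes para to one hydroxyl and ortho to the other, here the carbon next to bromine, because the site between the two hydroxyls reacts more slowly just as in resorcinol and orcinol, and this puts the future C4 carbon on C4a with bromine on C8a.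

Step 2
Reactants: 2 1-(2-bromo-4,6-dihydroxyphenyl)ethan-1-one
Product: 3 1-(6-bromo-2,4-dihydroxy-3-iodophenyl)ethan-1-one
Conditions: I2 (0.42 equiv), HIO3 (0.21 equiv), EtOH/H2O, 35 °C
Reagents that add atoms: iodine, [I][I]; iodic acid, OI(=O)=O
Why: Electrophilic aromatic iodination with the I2/HIO3 couple takes the carbon flanked by both hydroxyls (future C6), the known outcome for 2,4-dihydroxyacetophenone, and the only other free ring position is crowded by bromine.

Step 3
Reactants: 3 1-(6-bromo-2,4-dihydroxy-3-iodophenyl)ethan-1-one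
Product: 4 1-[2,4-bis(benzyloxy)-6-bromo-3-iodophenyl]ethan-1-one
Conditions: BnBr (2.5 equiv), K2CO3, DMF, 60 °C
Reagents that add atoms: benzyl bromide, BrCc1ccccc1
Why: Williamson ether synthesis on both phenols, the chelated one included at 60 °C in DMF, installs groups that survive base, hydride, palladium and copper and leave together in the last step.

Step 4
Reactants: 4 1-[2,4-bis(benzyloxy)-6-bromo-3-iodophenyl]ethan-1-one; 5 methyl 4-(benzyloxy)benzoate
Product: 6 1-[2,4-bis(benzyloxy)-6-bromo-3-iodophenyl]-3-[4-(benzyloxy)phenyl]propane-1,3-dione (drawn as the diketo tautomer)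
Conditions: KOtBu (2.2 equiv), THF, 0 °C → rt; aq HCl quench
Reagents that add atoms: none
Why: Crossed Claisen condensation between the only enolisable partner (the methyl ketone) and a non-enolisable benzoate is driven to completion by deprotonation of the 1,3-diketone, and at room temperature neither carbon–halogen bond nor a benzyl ether is touched by the alkoxide.

Step 5
Reactants: 6 1-[2,4-bis(benzyloxy)-6-bromo-3-iodophenyl]-3-[4-(benzyloxy)phenyl]propane-1,3-dione
Product: 7 (3S)-1-[2,4-bis(benzyloxy)-6-bromo-3-iodophenyl]-3-[4-(benzyloxy)phenyl]-3-hydroxypropan-1-one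
Conditions: RuCl(p-cymene)[(S,S)-TsDPEN] (2 mol %), HCO2H/Et3N (5:2), CH2Cl2, 35 °C
Reagents that add atoms: none
Why: Noyori–Ikariya asymmetric transfer hydrogenation, known for 1,3-diaryl-1,3-diketones, reduces the open 4-benzyloxybenzoyl carbonyl while the aroyl carbonyl flanked by Br and OBn is shielded, and the (S,S)-diamine ligand delivers hydride in the same sense that turns acetophenone into (S)-1-phenylethanol, which sets the future C2 as S.

Step 6
Reactants: 7 (3S)-1-[2,4-bis(benzyloxy)-6-bromo-3-iodophenyl]-3-[4-(benzyloxy)phenyl]-3-hydroxypropan-1-one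
Product: 8 (1S,3S)-1-[2,4-bis(benzyloxy)-6-bromo-3-iodophenyl]-3-[4-(benzyloxy)phenyl]propane-1,3-diol (anti)
Conditions: Me4NBH(OAc)3 (5 equiv), MeCN/AcOH (2:1), −30 → 0 °C
Reagents that add atoms: none
Why: Evans–Saksena reduction, in which the C3 hydroxyl replaces an acetate on boron and hydride is passed inside a chair-like six-membered transition state, gives the 1,3-anti diol and so sets C1 (future C4) as S, a centre that only has to be uniform because step 12 erases it.

Step 7
Reactants: 9 apigenin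
Product: 10 5,7-bis(benzyloxy)-2-[4-(benzyloxy)phenyl]-4H-chromen-4-one (tri-O-benzylapigenin)
Conditions: BnBr (4 equiv), K2CO3, DMF, 80 °C
Reagents that add atoms: benzyl bromide, BrCc1ccccc1
Why: Williamson ether synthesis with excess halide at 80 °C also alkylates the hydrogen-bonded 5-OH, which is needed both for protection and to steer the next step to C8''.

Step 8
Reactants: 10 5,7-bis(benzyloxy)-2-[4-(benzyloxy)phenyl]-4H-chromen-4-one
Product: 11 5,7-bis(benzyloxy)-2-[4-(benzyloxy)phenyl]-8-iodo-4H-chromen-4-one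
Conditions: NIS (1.1 equiv), TFA (0.2 equiv), MeCN/CH2Cl2, rt, dark
Reagents that add atoms: N-iodosuccinimide, O=C1CCC(=O)N1I
Why: Electrophilic aromatic iodination of fully O-alkylated 5,7-dioxygenated flavones is known to take C8, the carbon flanked by one alkoxy group and the ring oxygen, in preference to C6 between two benzyloxy groups, while the 4-benzyloxyphenyl ring and C3 are far less nucleophilic.

Step 9
Reactants: 11 5,7-bis(benzyloxy)-2-[4-(benzyloxy)phenyl]-8-iodo-4H-chromen-4-one
Product: 12 5,7-bis(benzyloxy)-2-[4-(benzyloxy)phenyl]-8-(4,4,5,5-tetramethyl-1,3,2-dioxaborolan-2-yl)-4H-chromen-4-one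
Conditions: B2pin2 (1.5 equiv), PdCl2(dppf) (5 mol %), KOAc (3 equiv), 1,4-dioxane, 90 °C
Reagents that add atoms: bis(pinacolato)diboron, CC1(C)OB(OC1(C)C)B1OC(C)(C)C(C)(C)O1
Why: Miyaura borylation exchanges the aryl iodide for a pinacol boronate under the weak base KOAc, conditions that leave the pyranone and the benzyl ethers alone and are established for halogenated flavones.

Step 10
Reactants: 8 (1S,3S)-1-[2,4-bis(benzyloxy)-6-bromo-3-iodophenyl]-3-[4-(benzyloxy)phenyl]propane-1,3-diol; 12 flavone 8-pinacolboronate (1.1 equiv)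
Product: 13 (1S,3S)-1-{2,4-bis(benzyloxy)-6-bromo-3-[5,7-bis(benzyloxy)-2-(4-benzyloxyphenyl)-4-oxo-4H-chromen-8-yl]phenyl}-3-[4-(benzyloxy)phenyl]propane-1,3-diol
Conditions: Pd(OAc)2 (5 mol %), SPhos (10 mol %), K3PO4 (3 equiv), toluene/H2O (10:1), 80 °C
Reagents that add atoms: none
Why: Suzuki–Miyaura coupling with a dialkylbiarylphosphine ligand, the catalyst class known to forge tetra-ortho-substituted biaryls, should join C6 to C8'' because zerovalent palladium inserts into the weaker C6–I bond before the C8a–Br bond that is shielded by the branched side chain, and because keeping both halogens on the electrophile excludes self-coupling of the boron partner.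

Step 11
Reactants: 13 (1S,3S)-1-{2,4-bis(benzyloxy)-6-bromo-3-[5,7-bis(benzyloxy)-2-(4-benzyloxyphenyl)-4-oxo-4H-chromen-8-yl]phenyl}-3-[4-(benzyloxy)phenyl]propane-1,3-diol
Product: 14 (2S,4S)-5,7-bis(benzyloxy)-2-[4-(benzyloxy)phenyl]-6-[5,7-bis(benzyloxy)-2-(4-benzyloxyphenyl)-4-oxo-4H-chromen-8-yl]chroman-4-ol (2,4-cis)
Conditions: CuI (20 mol %), 3,4,7,8-tetramethyl-1,10-phenanthroline (40 mol %), Cs2CO3 (2 equiv), 4 Å MS, toluene, 110 °C, Ar
Reagents that add atoms: none
Why: Cs2CO3 turns the C2 carbinol into its alkoxide on the phenanthroline-bound monovalent copper centre, this copper alkoxide activates the neighbouring C8a–Br bond by oxidative addition to a seven-membered trivalent cupracycle (Cu, O1, C2, C3, C4, C4a, C8a), and reductive elimination forms C8a–O1. The closest known reaction type is the intramolecular Ullmann-type O-arylation of 3-(2-haloaryl)-1-arylpropan-1-ols, which gives chromans and flavans. Ring C closes in a six-membered exo mode, the departing bromide lying outside the new pyran ring. No stereocentre is created: only the O–H bond of the (S)-carbinol is broken and neither an enone nor a quinone methide can arise under carbonate in toluene, so C2 stays S and C4 stays S. The step needs selectivity between the two hydroxyls and for one carbon–halogen bond; ring size secures the first, since the C4 alkoxide could only give a four-membered ring, and the second is secured because iodine was spent in step 10 and C8a–Br is the only halide left. Copper is preferred to palladium because its alkoxides are much less prone to beta-hydride loss from the two benzylic carbinols.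

Step 12
Reactants: 14 (2S,4S)-flavan-4-ol hexabenzyl ether
Product: 15 (2S)-5,7-bis(benzyloxy)-2-[4-(benzyloxy)phenyl]-6-[5,7-bis(benzyloxy)-2-(4-benzyloxyphenyl)-4-oxo-4H-chromen-8-yl]chroman-4-one
Conditions: Dess–Martin periodinane (1.5 equiv), NaHCO3, CH2Cl2, 0 °C → rt
Reagents that add atoms: none
Why: Dess–Martin oxidation converts the benzylic C4 alcohol into the ketone under buffered, essentially neutral conditions, so that the new flavanone is not opened to its chalcone and C2 stays S.

Step 13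
Reactants: 15 (2S)-flavanone hexabenzyl ether
Product: 16 (2S)-6-[5,7-dihydroxy-2-(4-hydroxyphenyl)-4-oxo-4H-chromen-8-yl]-5,7-dihydroxy-2-(4-hydroxyphenyl)chroman-4-one (target)
Conditions: H2 (1 atm), 10% Pd/C, THF/MeOH (1:1), rt
Reagents that add atoms: none
Why: Catalytic hydrogenolysis cleaves all six O-benzyl bonds at room temperature and one atmosphere without acid or base, conditions under which the flavone double bond, the aryl ketone and the cyclic C2–O1 bond are known to persist and the base-labile C2 centre cannot racemise.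

Compound list
1 | 5-bromoresorcinol | Oc1cc(O)cc(Br)c1 | starting material
2 | 1-(2-bromo-4,6-dihydroxyphenyl)ethan-1-one | CC(=O)c1c(O)cc(O)cc1Br | intermediate
3 | 1-(6-bromo-2,4-dihydroxy-3-iodophenyl)ethan-1-one | CC(=O)c1c(O)c(I)c(O)cc1Br | intermediate
4 | 1-[2,4-bis(benzyloxy)-6-bromo-3-iodophenyl]ethan-1-one | CC(=O)c1c(OCc2ccccc2)c(I)c(OCc2ccccc2)cc1Br | intermediate
5 | methyl 4-(benzyloxy)benzoate | COC(=O)c1ccc(OCc2ccccc2)cc1 | starting material
6 | 1-[2,4-bis(benzyloxy)-6-bromo-3-iodophenyl]-3-[4-(benzyloxy)phenyl]propane-1,3-dione | O=C(c1c(Br)cc(OCc2ccccc2)c(I)c1OCc1ccccc1)CC(=O)c1ccc(OCc2ccccc2)cc1 | intermediate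
7 | (3S)-1-[2,4-bis(benzyloxy)-6-bromo-3-iodophenyl]-3-[4-(benzyloxy)phenyl]-3-hydroxypropan-1-one | O=C(c1c(Br)cc(OCc2ccccc2)c(I)c1OCc1ccccc1)C[C@@H](c1ccc(OCc2ccccc2)cc1)O | intermediate
8 | (1S,3S)-1-[2,4-bis(benzyloxy)-6-bromo-3-iodophenyl]-3-[4-(benzyloxy)phenyl]propane-1,3-diol | O[C@H](c1c(Br)cc(OCc2ccccc2)c(I)c1OCc1ccccc1)C[C@@H](c1ccc(OCc2ccccc2)cc1)O | intermediate
9 | apigenin | O=c1cc(-c2ccc(O)cc2)oc2cc(O)cc(O)c12 | starting material
10 | 5,7-bis(benzyloxy)-2-[4-(benzyloxy)phenyl]-4H-chromen-4-one | O=c1cc(-c2ccc(OCc3ccccc3)cc2)oc2cc(OCc3ccccc3)cc(OCc3ccccc3)c12 | intermediate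
11 | 5,7-bis(benzyloxy)-2-[4-(benzyloxy)phenyl]-8-iodo-4H-chromen-4-one | O=c1cc(-c2ccc(OCc3ccccc3)cc2)oc2c(I)c(OCc3ccccc3)cc(OCc3ccccc3)c12 | intermediate
12 | 5,7-bis(benzyloxy)-2-[4-(benzyloxy)phenyl]-8-(4,4,5,5-tetramethyl-1,3,2-dioxaborolan-2-yl)-4H-chromen-4-one | O=c1cc(-c2ccc(OCc3ccccc3)cc2)oc2c(B3OC(C)(C)C(C)(C)O3)c(OCc3ccccc3)cc(OCc3ccccc3)c12 | intermediate
13 | (1S,3S)-1-{2,4-bis(benzyloxy)-6-bromo-3-[5,7-bis(benzyloxy)-2-(4-benzyloxyphenyl)-4-oxo-4H-chromen-8-yl]phenyl}-3-[4-(benzyloxy)phenyl]propane-1,3-diol | O[C@H](c1c(Br)cc(OCc2ccccc2)c(-c3c(OCc6ccccc6)cc(OCc6ccccc6)c4c(=O)cc(-c5ccc(OCc6ccccc6)cc5)oc34)c1OCc2ccccc2)C[C@@H](c1ccc(OCc2ccccc2)cc1)O | intermediate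
14 | (2S,4S)-5,7-bis(benzyloxy)-2-[4-(benzyloxy)phenyl]-6-[5,7-bis(benzyloxy)-2-(4-benzyloxyphenyl)-4-oxo-4H-chromen-8-yl]chroman-4-ol | O[C@H]1C[C@@H](c2ccc(OCc7ccccc7)cc2)Oc2cc(OCc7ccccc7)c(-c3c(OCc6ccccc6)cc(OCc6ccccc6)c4c(=O)cc(-c5ccc(OCc6ccccc6)cc5)oc34)c(OCc7ccccc7)c21 | intermediate
15 | (2S)-5,7-bis(benzyloxy)-2-[4-(benzyloxy)phenyl]-6-[5,7-bis(benzyloxy)-2-(4-benzyloxyphenyl)-4-oxo-4H-chromen-8-yl]chroman-4-one | O=C1C[C@@H](c2ccc(OCc7ccccc7)cc2)Oc2cc(OCc7ccccc7)c(-c3c(OCc6ccccc6)cc(OCc6ccccc6)c4c(=O)cc(-c5ccc(OCc6ccccc6)cc5)oc34)c(OCc7ccccc7)c21 | intermediate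
16 | (2S)-6-[5,7-dihydroxy-2-(4-hydroxyphenyl)-4-oxo-4H-chromen-8-yl]-5,7-dihydroxy-2-(4-hydroxyphenyl)chroman-4-one | O=C1C[C@@H](c2ccc(O)cc2)Oc2cc(O)c(-c3c(O)cc(O)c4c(=O)cc(-c5ccc(O)cc5)oc34)c(O)c21 | target

Total step count: 13. Longest linear sequence: 10 steps (steps 1–6 and 10–13). Steps 7–9 form the three-step flavone branch.

Steps most likely to fail

**Step 11.** Activation of the C8a–Br bond may be too slow on this crowded, electron-rich ring. Hydride transfer from the adjacent C4 alkoxide to copper, with reductive loss of bromine, could then overtake ring closure. The fallback closes ring C at its other end, O1–C2, by a Mitsunobu etherification with inversion, a known way from 1-aryl-3-(2-hydroxyaryl)propan-1-ols to flavans. It sets out from 6. Transfer hydrogenation with RuCl(p-cymene)[(R,R)-TsDPEN] should give the (3R)-hydroxy ketone F1. Narasaka–Prasad reduction (Et2BOMe, NaBH4, THF/MeOH, −78 °C) should give the syn (1S,3R)-iodo diol F2. Suzuki–Miyaura coupling with 12 under the conditions of step 10 should give the (1S,3R)-bromo biaryl diol F3. Miyaura borylation at C8a (B2pin2, PdCl2(dppf), KOAc, dioxane) should give the C8a pinacol boronate F4, and NaBO3·4H2O in THF/H2O should oxidise it to the C8a phenol F5. With PPh3 and DIAD in THF at 0 °C the phenol should displace the activated, less hindered C3 carbinol in a six-membered closure. This inverts R to S, and the fallback comes back to the route at 14.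

**Step 10.** Transmetalation at the doubly flanked C6 position may be slow. Protodeboronation of the flavone boronate, insertion of palladium into C8a–Br and reduction of the aryl palladium species by the free carbinols could then take over. The fallback moves the biaryl coupling forward to the cheap, achiral methyl ketone. That compound carries no carbinol, tolerates forcing and can be used in large excess, so that zerovalent palladium always meets a C–I bond. It sets out from 4 (2–3 equiv) and 12 (Pd(OAc)2, SPhos, K3PO4, toluene/H2O, 100 °C) to give the biaryl methyl ketone F6. Claisen condensation with 5 (KOtBu, THF) should give the biaryl 1,3-diketone F7. Transfer hydrogenation with RuCl(p-cymene)[(S,S)-TsDPEN] should give the biaryl (3S)-hydroxy ketone F8. Evans–Saksena reduction then brings the fallback back to the route at 13.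

**Step 6.** Hydride transfer from the mild triacetoxyborohydride may be too slow, because the carbonyl is shielded on both faces by the ortho Br and OBn groups. The acidic medium would then have time to dehydrate the aldol. The fallback gives up the anti relationship, which is of no consequence for the target, and uses chelation-activated external hydride delivery under non-acidic conditions. It sets out from 7. Narasaka–Prasad reduction (Et2BOMe, NaBH4, THF/MeOH, −78 °C) should give the syn (1R,3S)-iodo diol F9. Coupling with 12 as in step 10 should give the (1R,3S)-bromo biaryl diol F10. Copper-catalysed closure as in step 11 should give the 2,4-trans (2S,4R)-flavan-4-ol F11. Dess–Martin oxidation erases C4, and the fallback comes back to the route at 15.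

Further compounds
F1 | step 11 | (3R)-1-[2,4-bis(benzyloxy)-6-bromo-3-iodophenyl]-3-[4-(benzyloxy)phenyl]-3-hydroxypropan-1-one | O=C(c1c(Br)cc(OCc2ccccc2)c(I)c1OCc1ccccc1)C[C@H](c1ccc(OCc2ccccc2)cc1)O
F2 | step 11 | (1S,3R)-1-[2,4-bis(benzyloxy)-6-bromo-3-iodophenyl]-3-[4-(benzyloxy)phenyl]propane-1,3-diol | O[C@H](c1c(Br)cc(OCc2ccccc2)c(I)c1OCc1ccccc1)C[C@H](c1ccc(OCc2ccccc2)cc1)O
F3 | step 11 | (1S,3R)-1-{2,4-bis(benzyloxy)-6-bromo-3-[5,7-bis(benzyloxy)-2-(4-benzyloxyphenyl)-4-oxo-4H-chromen-8-yl]phenyl}-3-[4-(benzyloxy)phenyl]propane-1,3-diol | O[C@H](c1c(Br)cc(OCc2ccccc2)c(-c3c(OCc6ccccc6)cc(OCc6ccccc6)c4c(=O)cc(-c5ccc(OCc6ccccc6)cc5)oc34)c1OCc2ccccc2)C[C@H](c1ccc(OCc2ccccc2)cc1)O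
F4 | step 11 | (1S,3R)-1-{2,4-bis(benzyloxy)-3-[5,7-bis(benzyloxy)-2-(4-benzyloxyphenyl)-4-oxo-4H-chromen-8-yl]-6-(4,4,5,5-tetramethyl-1,3,2-dioxaborolan-2-yl)phenyl}-3-[4-(benzyloxy)phenyl]propane-1,3-diol | O[C@H](c1c(B7OC(C)(C)C(C)(C)O7)cc(OCc2ccccc2)c(-c3c(OCc6ccccc6)cc(OCc6ccccc6)c4c(=O)cc(-c5ccc(OCc6ccccc6)cc5)oc34)c1OCc2ccccc2)C[C@H](c1ccc(OCc2ccccc2)cc1)O
F5 | step 11 | (1S,3R)-1-{2,4-bis(benzyloxy)-3-[5,7-bis(benzyloxy)-2-(4-benzyloxyphenyl)-4-oxo-4H-chromen-8-yl]-6-hydroxyphenyl}-3-[4-(benzyloxy)phenyl]propane-1,3-diol | O[C@H](c1c(O)cc(OCc2ccccc2)c(-c3c(OCc6ccccc6)cc(OCc6ccccc6)c4c(=O)cc(-c5ccc(OCc6ccccc6)cc5)oc34)c1OCc2ccccc2)C[C@H](c1ccc(OCc2ccccc2)cc1)O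
F6 | step 10 | 8-[3-acetyl-2,6-bis(benzyloxy)-4-bromophenyl]-5,7-bis(benzyloxy)-2-[4-(benzyloxy)phenyl]-4H-chromen-4-one | CC(=O)c1c(Br)cc(OCc2ccccc2)c(-c3c(OCc6ccccc6)cc(OCc6ccccc6)c4c(=O)cc(-c5ccc(OCc6ccccc6)cc5)oc34)c1OCc2ccccc2
F7 | step 10 | 1-{2,4-bis(benzyloxy)-6-bromo-3-[5,7-bis(benzyloxy)-2-(4-benzyloxyphenyl)-4-oxo-4H-chromen-8-yl]phenyl}-3-[4-(benzyloxy)phenyl]propane-1,3-dione | O=C(c1c(Br)cc(OCc2ccccc2)c(-c3c(OCc6ccccc6)cc(OCc6ccccc6)c4c(=O)cc(-c5ccc(OCc6ccccc6)cc5)oc34)c1OCc2ccccc2)CC(=O)c1ccc(OCc2ccccc2)cc1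
F8 | step 10 | (3S)-1-{2,4-bis(benzyloxy)-6-bromo-3-[5,7-bis(benzyloxy)-2-(4-benzyloxyphenyl)-4-oxo-4H-chromen-8-yl]phenyl}-3-[4-(benzyloxy)phenyl]-3-hydroxypropan-1-one | O=C(c1c(Br)cc(OCc2ccccc2)c(-c3c(OCc6ccccc6)cc(OCc6ccccc6)c4c(=O)cc(-c5ccc(OCc6ccccc6)cc5)oc34)c1OCc2ccccc2)C[C@@H](c1ccc(OCc2ccccc2)cc1)O
F9 | step 6 | (1R,3S)-1-[2,4-bis(benzyloxy)-6-bromo-3-iodophenyl]-3-[4-(benzyloxy)phenyl]propane-1,3-diol | O[C@@H](c1c(Br)cc(OCc2ccccc2)c(I)c1OCc1ccccc1)C[C@@H](c1ccc(OCc2ccccc2)cc1)O
F10 | step 6 | (1R,3S)-1-{2,4-bis(benzyloxy)-6-bromo-3-[5,7-bis(benzyloxy)-2-(4-benzyloxyphenyl)-4-oxo-4H-chromen-8-yl]phenyl}-3-[4-(benzyloxy)phenyl]propane-1,3-diol | O[C@@H](c1c(Br)cc(OCc2ccccc2)c(-c3c(OCc6ccccc6)cc(OCc6ccccc6)c4c(=O)cc(-c5ccc(OCc6ccccc6)cc5)oc34)c1OCc2ccccc2)C[C@@H](c1ccc(OCc2ccccc2)cc1)O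
F11 | step 6 | (2S,4R)-5,7-bis(benzyloxy)-2-[4-(benzyloxy)phenyl]-6-[5,7-bis(benzyloxy)-2-(4-benzyloxyphenyl)-4-oxo-4H-chromen-8-yl]chroman-4-ol | O[C@@H]1C[C@@H](c2ccc(OCc7ccccc7)cc2)Oc2cc(OCc7ccccc7)c(-c3c(OCc6ccccc6)cc(OCc6ccccc6)c4c(=O)cc(-c5ccc(OCc6ccccc6)cc5)oc34)c(OCc7ccccc7)c21
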